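You must decide when to stop the flask, and I would decide by one number read off the two earlier runs, with Z frozen at its charge.

| flask | L | Z | remark | time |
|---|---|---|---|---|
| blue | 0.46 M (fed, over 15 h) | 1.5 mM | run made earlier |  |
| green | 0.46 M (fed, over 15 h) | 3.4 mM | run made earlier |  |
| flask | 0.46 M (fed, over 15 h) | 2.3 mM |  | 15 d |

| run | time / d | D / % |
|---|---|---|
| blue | 1.25 | 9.4 |
| blue | 2.50 | 16.8 |
| blue | 5.00 | 21.9 |
| blue | 10.0 | 23.4 |
| blue | 20.0 | 21.5 |
| green | 1.25 | 21.9 |
| green | 2.50 | 31.5 |
| green | 5.00 | 32.3 |
| green | 10.0 | 26.5 |
| green | 20.0 | 20.5 |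

(standard deviation of a reading: 1 percentage point)



1. time, not beyond 15 d, at which the flask holds most D
2. the amount of D, in percent of the L charged, at that time

Over the first 1.25 d, D gains 0.0752 d⁻¹ of the charge in the blue run and 0.175 d⁻¹ in the green run. These rates stand in the ratio 2.33, close to the ratio of Z, 2.27, so I treat the start as pseudo-first-order, with pace in proportion to Z.

In the green run the gain then slows to 0.0768 d⁻¹, a factor of 0.439. From 2.50 d to 5.00 d it slows by a further factor of 0.0417, and those two readings differ by less than their scatter. So I read the end of the green gain near 3.75 d, the middle of that stretch, a reading that carries their scatter, and this gives 12.7 mM·d: this is the stopping dose, Z multiplied by the time at which D stops gaining, for this charge and this feed of L.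

For the blue run it gives 8.50 d, inside the stretch from 5.00 d to 10.0 d where blue D gains 1.5 percentage points. For the flask it gives 5.54 d. Going along ln Z between the highest readings of the two runs, I expect about 28.0% of the charge as D in the flask.

The forecast, holding that “consumption of L scales about with Z”, gives 28.3% (range 26.5% to 30%) at 5.8 d (range 4.5 d to 7.5 d), later than my time.

The flask holds most D at 5.14 d, namely 28.8% of the charge, and at 6.42 d it still holds 28.4%.

    D ⇌ G (K = 3.00, k = 4.02 × 10⁻⁶ s⁻¹)
    G + Z ⇌ E + Z, rate k2*[Z]*[G] forward; the back reaction follows from the equilibrium constant (K = 2.22, k = 7.17 × 10⁻⁵ M⁻¹ s⁻¹)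
    L + Z ⇌ D + Z, rate k3*[L]*[Z] forward; the back reaction follows from the equilibrium constant (K = 3.00, k = 0.00105 M⁻¹ s⁻¹)

Z stands at 100% of its charge at 15.0 d in the flask, so the freezing holds there. The flask's own stopping dose is 11.8 mM·d, a little below the 12.7 mM·d I carried. Now take the neighbouring flask, changed in one setting, with Z at 9.2 × 10⁻⁴ M. The carried dose puts its stop at 13.9 d, close to the end of the allowed time, so D there should be nearly level by 15.0 d. Within the allowed time that neighbouring flask reaches a highest D of 20.7%, and at 15.0 d it holds 20.7% as D, with 33.6% still as L.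

The runs are calculated for substances that don't exist, noise included.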